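The plan cuts two neighbouring bonds of flavone ring A: C8–C2 of the piperidine and the aryl–oxygen bond beside it. C8 is flanked by the oxygen-bearing carbons C7 and C8a and faces the C5 methoxy group across the ring. A benzylic amine carbon next to a phenolic oxygen is what a cyclic nitrone leaves after adding to an aryne. One [3+2] cycloaddition thus joins arene and piperidine, delivers that oxygen and creates the (racemic) stereocentre. The precursor is a 2-silylaryl triflate with 3-benzyloxy and 5-methoxy groups. Methylation, hydrogenolysis, iodination and carbonylative alkyne annulation finish the pyranone. Salt resolution comes last, when ring A is least prone to retro-Mannich racemisation.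

Key step: step 6

Assumption: the (R)-base is taken to form the less soluble salt with one enantiomer of O,O'-di-p-toluoyltartaric acid. A salt screen settles the choice. The absolute configuration is to be confirmed by single-crystal diffraction of the salt, with the acid as internal reference.

Step 1
Reactants: 1 5-methoxyresorcinol
Product: 2 5-methoxy-1,3-phenylene bis(N,N-diethylcarbamate)
Conditions: Et2NCOCl (2.5 equiv), K2CO3, MeCN, reflux
Reagents that add atoms: N,N-diethylcarbamoyl chloride, CCN(CC)C(Cl)=O
Why: Double O-carbamoylation (nucleophilic acyl substitution) turns both phenols into the strongest oxygen-based directing groups for lithiation and keeps the arene symmetric, so that C2 becomes the uniquely activated position.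

Step 2
Reactants: 2 5-methoxy-1,3-phenylene bis(N,N-diethylcarbamate)
Product: 4 5-methoxy-2-(trimethylsilyl)-1,3-phenylene bis(N,N-diethylcarbamate), via 2-lithio bis-carbamate 3 (not isolated)
Conditions: s-BuLi, TMEDA, THF, −78 °C; then TMSCl, −78 °C → rt
Reagents that add atoms: chlorotrimethylsilane, C[Si](C)(C)Cl
Why: Directed ortho-metalation: C2 lies between two carbamates whose joint coordination and acidifying effect outweigh the carbamate/methoxy-flanked C4 and C6, and at −78 °C aryllithium 3 is silylated before an anionic ortho-Fries shift can set in.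

Step 3
Reactants: 4 5-methoxy-2-(trimethylsilyl)-1,3-phenylene bis(N,N-diethylcarbamate)
Product: 5 5-methoxy-2-(trimethylsilyl)benzene-1,3-diol
Conditions: LiAlH4, THF, 0 °C → 40 °C; cold NH4Cl-buffered aqueous quench; crude diol carried on without silica gel
Reagents that add atoms: none
Why: Hydride reduction of the aryl carbamates expels both phenoxides and takes the carbamoyl carbon on to an N-methyl group while leaving the aryl–silicon bond alone, which hot aqueous alkali would endanger, and the buffered quench protects this very electron-rich arylsilane from protodesilylation.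

Step 4
Reactants: 5 5-methoxy-2-(trimethylsilyl)benzene-1,3-diol; 6 benzyl bromide
Product: 7 3-(benzyloxy)-5-methoxy-2-(trimethylsilyl)phenol
Conditions: 6 (0.9 equiv), K2CO3 (1.0 equiv), dry acetone, rt
Reagents that add atoms: none
Why: Williamson ether synthesis on two homotopic hydroxyls, so only the degree of alkylation needs control, which a slight deficit of 6, one equivalent of mild base and recycling of recovered 5 provide.

Step 5
Reactants: 7 3-(benzyloxy)-5-methoxy-2-(trimethylsilyl)phenol
Product: 8 3-(benzyloxy)-5-methoxy-2-(trimethylsilyl)phenyl trifluoromethanesulfonate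
Conditions: PhNTf2, DBU, MeCN, rt
Reagents that add atoms: N-phenylbis(trifluoromethanesulfonimide), O=S(=O)(N(c1ccccc1)S(=O)(=O)C(F)(F)F)C(F)(F)F
Why: Triflyl transfer from N-phenyltriflimide to the amidine-generated phenoxide is the usual acid-free closing step for o-silylaryl triflates and tolerates the flanking trimethylsilyl group and both ethers.

Step 6
Reactants: 8 3-(benzyloxy)-5-methoxy-2-(trimethylsilyl)phenyl trifluoromethanesulfonate; 9 N-hydroxypiperidine
Product: 12 racemic 4-benzyloxy-6-methoxy-2,3-dihydro-1,2-benzisoxazole whose N2 and C3 are shared with a piperidine ring, via 2,3,4,5-tetrahydropyridine 1-oxide 10 (not isolated), via 3-benzyloxy-5-methoxybenzyne 11 (not isolated)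
Conditions: a) 9 (2 equiv), MnO2, 4 Å molecular sieves, CH2Cl2, 0 °C, filter through Celite; b) filtrate added at once to 8, CsF (3 equiv), MeCN, rt
Reagents that add atoms: none
Why: Fluoride attacks silicon of 8 and triflate departs to give aryne 11, whose strained in-plane π bond takes up the 1,3-dipole 10 in a concerted but asynchronous [3+2] cycloaddition, a reaction type well documented for o-silylaryl triflate-derived arynes with acyclic and cyclic nitrones. The five-membered isoxazoline ring is closed by the cycloaddition itself, its two new bonds (aryl C–O and aryl C–C2 of the piperidine) arising in one intermolecular event with the C–O bond running ahead. The step needs regioselectivity: the inductively withdrawing benzyloxy group at C3 widens the internal angle at C1, so the nucleophilic nitrone oxygen bonds at C1 and the nitrone carbon at C2 next to OBn, as 3-alkoxy- and 3,5-dialkoxybenzynes behave towards other nucleophiles, and the weaker opposing bias of the remote 5-methoxy group should not overturn this. The new stereocentre (piperidine C2) forms from two achiral partners without any controlling element and is therefore racemic, while the ring-fusion nitrogen inverts and carries no lasting information. Excess nitrone made just before use offsets its tendency to oligomerise, and the mild fluoride source spares the benzyl and methyl ethers.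

Step 7
Reactants: 12 racemic piperidine-fused dihydrobenzisoxazole cycloadduct
Product: 14 racemic 2-(2,6-dihydroxy-4-methoxyphenyl)-1-methylpiperidinium triflate, via N-methylisoxazolinium triflate 13 (not isolated)
Conditions: MeOTf (1.1 equiv), CH2Cl2, 0 °C → rt, evaporate; then H2 (1 atm), Pd/C, MeOH, rt; filter, evaporate
Reagents that add atoms: methyl trifluoromethanesulfonate, COS(=O)(=O)C(F)(F)F
Why: SN2 methylation of the weakly basic isoxazoline nitrogen needs the powerful methyl triflate and meets no free hydroxyl at this stage, and catalytic hydrogenolysis then cleaves the activated N–O bond and the benzyl ether together, the crowded protonated benzylic C–N bond being far slower to react; the stereocentre stays racemic.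

Step 8
Reactants: 14 racemic 2-(2,6-dihydroxy-4-methoxyphenyl)-1-methylpiperidinium triflate
Product: 15 racemic 4-iodo-5-methoxy-2-(1-methylpiperidin-2-yl)benzene-1,3-diol
Conditions: NIS (1.0 equiv), MeCN, −20 → 0 °C, dark; aq NaHCO3 work-up
Reagents that add atoms: N-iodosuccinimide, O=C1CCC(=O)N1I
Why: Electrophilic aromatic iodination: the two open ring positions are interchanged by rotation about the aryl–piperidine bond and each is activated by three oxygen donors, the ammonium form shields nitrogen from oxidation, and one equivalent of reagent in the cold should stop at the monoiodide.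

Step 9
Reactants: 15 racemic 4-iodo-5-methoxy-2-(1-methylpiperidin-2-yl)benzene-1,3-diol; 16 phenylacetylene
Product: 19 racemic 7-hydroxy-5-methoxy-8-(1-methylpiperidin-2-yl)-2-phenyl-4H-chromen-4-one, via aryl alkynyl ketone 17 (not isolated), via diethylamino enone 18 (not isolated)
Conditions: PdCl2(PPh3)2 (5 mol %), CO (balloon, up to 5 bar if slow), 16 (1.5 equiv), Et2NH/DMF, 60 °C
Reagents that add atoms: carbon monoxide, [C-]#[O+]
Why: Carbonylative Sonogashira coupling with in situ cyclisation, a known flavone synthesis from o-iodophenols: zerovalent palladium inserts into the carbon–iodine bond, CO insertion and alkynylation give 17, diethylamine adds to give 18, and the only hydroxyl ortho to the ketone displaces the amine in a 6-endo sense, which avoids the 5-exo aurone mode.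

Step 10
Reactants: 19 racemic 7-hydroxy-5-methoxy-8-(1-methylpiperidin-2-yl)-2-phenyl-4H-chromen-4-one
Product: 20 1:1 salt of the (R)-flavone base with O,O'-di-p-toluoyltartaric acid
Conditions: O,O'-di-p-toluoyltartaric acid (0.5 equiv, using the enantiomer that gives the less soluble salt with the (R)-base), EtOH, 45 °C → 5 °C; recrystallise until chiral HPLC shows a single enantiomer
Reagents that add atoms: O,O'-di-p-toluoyltartaric acid, OC(=O)C(OC(=O)c1ccc(C)cc1)C(OC(=O)c1ccc(C)cc1)C(O)=O
Why: Classical resolution by diastereomeric salt crystallisation (half-equivalent method): the basic N-methylpiperidine pairs with the chiral diacid, the less soluble salt selects the (R)-configured piperidine C2, and because only a neutralisation follows, no later step can erode the enantiomeric purity.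

Step 11
Reactants: 20 (R)-flavone di-p-toluoyltartrate salt
Product: 21 (R)-7-hydroxy-5-methoxy-8-(1-methylpiperidin-2-yl)-2-phenyl-4H-chromen-4-one
Conditions: aq NaHCO3 (pH about 8), CH2Cl2, 0 °C → rt
Reagents that add atoms: none
Why: Simple acid–base liberation under cold, weakly basic conditions breaks no bond at the stereocentre and gives the free (R)-base.

Compound list
1 | 5-methoxyresorcinol | COc1cc(O)cc(O)c1 | starting material
2 | 5-methoxy-1,3-phenylene bis(N,N-diethylcarbamate) | COc1cc(OC(=O)N(CC)CC)cc(OC(=O)N(CC)CC)c1 | intermediate
3 | 2-lithio-5-methoxy-1,3-phenylene bis(N,N-diethylcarbamate) | COc1cc(OC(=O)N(CC)CC)c([Li])c(OC(=O)N(CC)CC)c1 | intermediate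
4 | 5-methoxy-2-(trimethylsilyl)-1,3-phenylene bis(N,N-diethylcarbamate) | COc1cc(OC(=O)N(CC)CC)c([Si](C)(C)C)c(OC(=O)N(CC)CC)c1 | intermediate
5 | 5-methoxy-2-(trimethylsilyl)benzene-1,3-diol | COc1cc(O)c([Si](C)(C)C)c(O)c1 | intermediate
6 | benzyl bromide | BrCc1ccccc1 | starting material
7 | 3-(benzyloxy)-5-methoxy-2-(trimethylsilyl)phenol | COc1cc(O)c([Si](C)(C)C)c(OCc2ccccc2)c1 | intermediate
8 | 3-(benzyloxy)-5-methoxy-2-(trimethylsilyl)phenyl trifluoromethanesulfonate | COc1cc(OCc2ccccc2)c([Si](C)(C)C)c(OS(=O)(=O)C(F)(F)F)c1 | intermediate
9 | N-hydroxypiperidine | ON1CCCCC1 | starting material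
10 | 2,3,4,5-tetrahydropyridine 1-oxide | [O-][N+]1=CCCCC1 | intermediate
11 | 3-benzyloxy-5-methoxybenzyne | COC1=CC#CC(OCc2ccccc2)=C1 | intermediate
12 | racemic 4-benzyloxy-6-methoxy piperidine-fused 2,3-dihydro-1,2-benzisoxazole | COc1cc(OCc2ccccc2)c2c(c1)ON1CCCCC21 | intermediate
13 | racemic N-methyl quaternary triflate of 12 | COc1cc(OCc2ccccc2)c2c(c1)O[N+]1(C)CCCCC21.[O-]S(=O)(=O)C(F)(F)F | intermediate
14 | racemic 2-(2,6-dihydroxy-4-methoxyphenyl)-1-methylpiperidinium triflate | COc1cc(O)c(C2CCCC[NH+]2C)c(O)c1.[O-]S(=O)(=O)C(F)(F)F | intermediate
15 | racemic 4-iodo-5-methoxy-2-(1-methylpiperidin-2-yl)benzene-1,3-diol | COc1cc(O)c(C2CCCCN2C)c(O)c1I | intermediate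
16 | phenylacetylene | C#Cc1ccccc1 | starting material
17 | racemic 1-[2,4-dihydroxy-6-methoxy-3-(1-methylpiperidin-2-yl)phenyl]-3-phenylprop-2-yn-1-one | COc1cc(O)c(C2CCCCN2C)c(O)c1C(=O)C#Cc1ccccc1 | intermediate
18 | racemic 3-(diethylamino)-1-[2,4-dihydroxy-6-methoxy-3-(1-methylpiperidin-2-yl)phenyl]-3-phenylprop-2-en-1-one | COc1cc(O)c(C2CCCCN2C)c(O)c1C(=O)C=C(N(CC)CC)c1ccccc1 | intermediate
19 | racemic 7-hydroxy-5-methoxy-8-(1-methylpiperidin-2-yl)-2-phenyl-4H-chromen-4-one | COc1cc(O)c(C2CCCCN2C)c2oc(-c3ccccc3)cc(=O)c12 | intermediate
20 | 1:1 salt of the (R)-flavone base with O,O'-di-p-toluoyltartaric acid (one enantiomer; configuration of the acid not encoded in the SMILES here or in step 10) | COc1cc(O)c([C@H]2CCCCN2C)c2oc(-c3ccccc3)cc(=O)c12.OC(=O)C(OC(=O)c1ccc(C)cc1)C(OC(=O)c1ccc(C)cc1)C(O)=O | intermediate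
21 | (R)-7-hydroxy-5-methoxy-8-(1-methylpiperidin-2-yl)-2-phenyl-4H-chromen-4-one (CNP0152057.1) | COc1cc(O)c([C@H]2CCCCN2C)c2oc(-c3ccccc3)cc(=O)c12 | target

Total step count: 11. Longest linear sequence: 11 steps (1 → 21); 9 enters inside step 6 and needs no separate step.

Steps most likely to fail

Step 6. The nitrone may self-condense faster than the slowly released aryne traps it. Regiocontrol may be incomplete. Basic fluoride may also open the N–O bond of the cycloadduct by elimination.

The fallback replaces the cycloaddition by polar addition of an aryllithium that already carries both oxygens.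
- It sets out from 1. MOMCl/i-Pr2NEt gives 1-methoxy-3,5-bis(methoxymethoxy)benzene F1.
- n-BuLi in THF at 0 °C metalates the position between the two chelating acetal ethers to give 2-lithio-5-methoxy-1,3-bis(methoxymethoxy)benzene F2.
- F2 adds at −78 °C to a dried THF solution of 10 to give racemic 2-[4-methoxy-2,6-bis(methoxymethoxy)phenyl]piperidin-1-ol F3.
- Zn in AcOH cleaves the N–O bond to racemic 2-[4-methoxy-2,6-bis(methoxymethoxy)phenyl]piperidine F4.
- Aqueous HCHO with NaBH(OAc)3 gives racemic 2-[4-methoxy-2,6-bis(methoxymethoxy)phenyl]-1-methylpiperidine F5.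
- TfOH in MeOH at 40 °C removes both acetals, and the route is rejoined at 14.

Step 9. Several processes could take over:
- oxidative addition into the electron-rich, doubly ortho-substituted iodide may be sluggish;
- iodine may be lost reductively;
- diethylamine may capture the acyl-palladium species in place of the alkyne;
- direct coupling without CO uptake may occur;
- ring closure may go 5-exo.

The fallback builds the pyranone by acylation chemistry and needs neither 15 nor palladium.
- It sets out from 14. Friedel–Crafts acetylation (Ac2O, BF3·OEt2, then aq NaOH/MeOH to cleave O-acetates) gives racemic 1-[2,4-dihydroxy-6-methoxy-3-(1-methylpiperidin-2-yl)phenyl]ethanone F6.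
- Excess LiN(SiMe3)2 in THF at −78 °C followed by one equivalent of benzoyl chloride C-acylates the polyanion. This is a Claisen-type shortcut of the Baker–Venkataraman sequence and gives racemic 1-[2,4-dihydroxy-6-methoxy-3-(1-methylpiperidin-2-yl)phenyl]-3-phenylpropane-1,3-dione F7.
- AcOH with catalytic H2SO4 at 95 °C cyclodehydrates F7, and the route is rejoined at 19. Hot acid is harmless there because the material is still racemic.

Step 10. The salt may oil out. The two diastereomeric salts may differ too little in solubility, or they may co-crystallise.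

The fallback gives up salt formation altogether. It sets out from 19, which is separated by preparative supercritical-fluid chromatography on an amylose tris(3,5-dimethylphenylcarbamate) phase (CO2/MeOH with a little Et2NH). The (R)-enantiomer is collected directly as 21, by-passing 20. This detour makes no new compound F0.

Further compounds
F1 | step 6 | 1-methoxy-3,5-bis(methoxymethoxy)benzene | COCOc1cc(OC)cc(OCOC)c1
F2 | step 6 | 2-lithio-5-methoxy-1,3-bis(methoxymethoxy)benzene | COCOc1cc(OC)cc(OCOC)c1[Li]
F3 | step 6 | racemic 2-[4-methoxy-2,6-bis(methoxymethoxy)phenyl]piperidin-1-ol | COCOc1cc(OC)cc(OCOC)c1C1CCCCN1O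
F4 | step 6 | racemic 2-[4-methoxy-2,6-bis(methoxymethoxy)phenyl]piperidine | COCOc1cc(OC)cc(OCOC)c1C1CCCCN1
F5 | step 6 | racemic 2-[4-methoxy-2,6-bis(methoxymethoxy)phenyl]-1-methylpiperidine | COCOc1cc(OC)cc(OCOC)c1C1CCCCN1C
F6 | step 9 | racemic 1-[2,4-dihydroxy-6-methoxy-3-(1-methylpiperidin-2-yl)phenyl]ethanone | COc1cc(O)c(C2CCCCN2C)c(O)c1C(C)=O
F7 | step 9 | racemic 1-[2,4-dihydroxy-6-methoxy-3-(1-methylpiperidin-2-yl)phenyl]-3-phenylpropane-1,3-dione | COc1cc(O)c(C2CCCCN2C)c(O)c1C(=O)CC(=O)c1ccccc1
F0 | step 10 | none | none
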